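The hard part of the target is the trimethylcyclohexene ring, whose quaternary C(CH3)2 carbon is allylic to the tetrasubstituted ring C=C. A temporary carboxyl group on the ring CH2 next to C(CH3)2 turns this array into a γ,δ-unsaturated acid. The C(CH3)2–CH2 ring bond can therefore be made by Ireland–Claisen rearrangement of a lactone. In one operation the step closes the carbocycle, builds the quaternary carbon and fixes the position of the ring alkene. Its precursor is a 6-methyl-6-alkenyl-δ-valerolactone, assembled from C6-lithiated geraniol (which brings the E alkene) and methyl 5-oxohexanoate. Decarboxylation, methylenation and a B-alkyl Suzuki coupling with a glycidate-derived (R)-iodobutenolide finish the target.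

Key step: step 4

Remark: 2 and 6–11 are used as racemates. Their stereocentres disappear before 12, so only C4 of the butenolide (taken from methyl (R)-glycidate) needs control.

Step 1
Reactants: 1 geranyl acetate
Product: 2 (2E)-6,7-dibromo-3,7-dimethyloct-2-en-1-yl acetate (racemic)
Conditions: Br2 (1.0 equiv), CH2Cl2, −78 °C
Reagents that add atoms: bromine, BrBr
Why: Electrophilic anti addition of bromine; the allylic acetate deactivates the 2,3-alkene, so one equivalent should add only to the more electron-rich 6,7-alkene, and the single new stereocentre (C6) is lost in step 2.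

Step 2
Reactants: 2 (2E)-6,7-dibromo-3,7-dimethyloct-2-en-1-yl acetate
Product: 3 (2E)-6-bromo-3,7-dimethylocta-2,6-dien-1-ol (6-bromogeraniol)
Conditions: KOH, EtOH, reflux
Reagents that add atoms: none
Why: E2 dehydrobromination in which hydroxide removes the acidified C6–H geminal to bromine, antiperiplanar to the tertiary C7–Br, to give the tetrasubstituted vinyl bromide (no E/Z issue, since C7 carries two methyls); the acetate is saponified in the same pot.

Step 3
Reactants: 3 6-bromogeraniol; 4 methyl 5-oxohexanoate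
Product: 7 6-[(6E)-8-hydroxy-2,6-dimethylocta-2,6-dien-3-yl]-6-methyloxan-2-one (racemic), via dilithio species 5 (not isolated), via open-chain dilithium dialkoxide 6 (not isolated)
Conditions: MeLi (1.05 equiv), Et2O/THF, −78 °C; t-BuLi (2.1 equiv), −78 °C; CeCl3, −78 °C; then 4, −78 °C → rt; aq. NH4Cl
Reagents that add atoms: none
Why: O–H deprotonation and bromine–lithium exchange give the vinyllithium; its organocerium form should add 1,2 to the ketone of 4 faster than it enolises it or attacks the ester, and the tertiary alkoxide then lactonises (6-exo-trig) with loss of methoxide, giving a racemic new stereocentre of no consequence.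

Step 4
Reactants: 7 6-[(6E)-8-hydroxy-2,6-dimethylocta-2,6-dien-3-yl]-6-methyloxan-2-one
Product: 10 3-[(3E)-5-hydroxy-3-methylpent-3-en-1-yl]-2,2,4-trimethylcyclohex-3-ene-1-carboxylic acid (racemic), via bis-silylated ketene acetal 8 (not isolated), via silyl ester 9 (not isolated)
Conditions: LDA (2.3 equiv), Me3SiCl/Et3N (internal quench), THF, −78 °C → rt; toluene, 110 °C; then aq. citric acid, MeOH
Reagents that add atoms: none
Why: After the hydroxyl proton, LDA removes the only enolisable lactone α-proton and Me3SiCl traps the enolate on oxygen as the endocyclic silyl ketene acetal 8, which on heating undergoes a concerted suprafacial [3,3]-sigmatropic shift: ketene-acetal carbon C3 bonds to the C(CH3)2 terminus of the alkenyl group while the tertiary allylic C6–O bond breaks. This is the Ireland–Claisen rearrangement in its lactone (alicyclic Claisen) form, a reaction type known for 6-alkenyl-δ-valerolactones. The six-membered carbocycle closes through a boat-like, bicyclo[2.2.2]-type transition state because the two-carbon tether C4–C5 links both ends of the rearranging array, so the O–C(=O) unit leaves the ring and the two alkene carbons take its place. The only new stereocentre (C1, bearing CO2H) forms as a racemate from racemic 7 and is irrelevant because step 5 erases it. The step needs O- over C-silylation, and rearrangement faster than ionisation or elimination at the tertiary allylic C–O bond; the internal Me3SiCl/Et3N quench at −78 °C and acid-free heating in a non-polar solvent should secure this, and the remote E-trisubstituted alkene cannot take part because it is not allylic to the ring oxygen. The position of the new tetrasubstituted C=C is dictated by the mechanism, so no alkene regioisomers can arise.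

Step 5
Reactants: 10 3-[(3E)-5-hydroxy-3-methylpent-3-en-1-yl]-2,2,4-trimethylcyclohex-3-ene-1-carboxylic acid
Product: 12 (2E)-3-methyl-5-(2,6,6-trimethylcyclohex-1-en-1-yl)pent-2-en-1-ol (β-monocyclofarnesol), via thiohydroxamate ester 11 (not isolated)
Conditions: 2-mercaptopyridine N-oxide, DCC, CH2Cl2, 0 °C, dark; then t-BuSH, hν (W lamp), rt
Reagents that add atoms: none
Why: Barton reductive decarboxylation; without DMAP the acidic N-hydroxythione is acylated in preference to the primary alcohol, and the fast hydrogen donor t-BuSH should trap the secondary ring radical before it attacks the neighbouring ring alkene, which removes the temporary carboxyl group and its stereocentre.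

Step 6
Reactants: 12 β-monocyclofarnesol
Product: 13 (2E)-3-methyl-5-(2,6,6-trimethylcyclohex-1-en-1-yl)pent-2-enal
Conditions: MnO2, CH2Cl2, rt
Reagents that add atoms: none
Why: Chemoselective MnO2 oxidation of a primary allylic alcohol, which leaves the isolated alkenes untouched and should keep the E geometry of the enal.

Step 7
Reactants: 13 (2E)-3-methyl-5-(2,6,6-trimethylcyclohex-1-en-1-yl)pent-2-enal
Product: 14 1,3,3-trimethyl-2-[(3E)-3-methylhexa-3,5-dien-1-yl]cyclohex-1-ene
Conditions: Ph3PCH3Br, n-BuLi, THF, −78 → 0 °C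
Reagents that add atoms: methyltriphenylphosphonium bromide, C[P+](c1ccccc1)(c1ccccc1)c1ccccc1.[Br-]
Why: Wittig methylenation; the non-stabilised ylide adds 1,2 to the enal at low temperature and installs the terminal vinyl group without touching the E-trisubstituted alkene.

Step 8
Reactants: 15 tert-butyldimethyl(prop-2-yn-1-yloxy)silane; 16 methyl (2R)-oxirane-2-carboxylate (methyl (R)-glycidate)
Product: 18 methyl (2R)-6-[(tert-butyldimethylsilyl)oxy]-2-hydroxyhex-4-ynoate, via lithium acetylide 17 (not isolated)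
Conditions: n-BuLi, THF, −78 °C; BF3·OEt2; then 16, −78 °C; aq. NH4Cl
Reagents that add atoms: none
Why: BF3-promoted SN2 opening of the epoxide by the acetylide at the unsubstituted C3 (epoxide alkynylation), tolerated by the ester at −78 °C; the C2–O bond is not touched, so the (R) centre of the chiral-pool epoxide becomes C4 of the target.

Step 9
Reactants: 18 methyl (2R)-6-[(tert-butyldimethylsilyl)oxy]-2-hydroxyhex-4-ynoate
Product: 19 methyl (2R)-2-acetoxy-6-[(tert-butyldimethylsilyl)oxy]hex-4-ynoate
Conditions: Ac2O, pyridine, DMAP (cat.), CH2Cl2, 0 °C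
Reagents that add atoms: acetic anhydride, CC(=O)OC(C)=O
Why: Standard O-acetylation of a secondary alcohol, which supplies the two carbons C1 and C2 of the butenolide without touching the stereocentre.

Step 10
Reactants: 19 methyl (2R)-2-acetoxy-6-[(tert-butyldimethylsilyl)oxy]hex-4-ynoate
Product: 20 (5R)-5-{4-[(tert-butyldimethylsilyl)oxy]but-2-yn-1-yl}-4-hydroxyfuran-2(5H)-one (tetronic acid)
Conditions: LiHMDS (2.5 equiv), THF, −78 → 0 °C; then aq. HCl to pH 2
Reagents that add atoms: none
Why: Dieckmann condensation (5-exo-trig) of the kinetically formed acetate enolate onto the methyl ester; the resulting tetronate anion protects the adjacent C–H from deprotonation, so the configuration should be retained.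

Step 11
Reactants: 20 (5R)-5-{4-[(tert-butyldimethylsilyl)oxy]but-2-yn-1-yl}-4-hydroxyfuran-2(5H)-one
Product: 21 (2R)-2-{4-[(tert-butyldimethylsilyl)oxy]but-2-yn-1-yl}-5-oxo-2,5-dihydrofuran-3-yl trifluoromethanesulfonate
Conditions: Tf2O, i-Pr2NEt, CH2Cl2, −78 °C
Reagents that add atoms: trifluoromethanesulfonic anhydride, FC(F)(F)S(=O)(=O)OS(=O)(=O)C(F)(F)F
Why: O-sulfonylation of the acidic enol of a tetronic acid; the hindered amine and low temperature are chosen to avoid γ-deprotonation at the stereocentre.

Step 12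
Reactants: 21 (2R)-2-{4-[(tert-butyldimethylsilyl)oxy]but-2-yn-1-yl}-5-oxo-2,5-dihydrofuran-3-yl trifluoromethanesulfonate
Product: 22 (5R)-5-{4-[(tert-butyldimethylsilyl)oxy]but-2-yn-1-yl}-4-(hydroxymethyl)furan-2(5H)-one
Conditions: Bu3SnCH2OH, Pd(PPh3)4 (cat.), LiCl, THF, 65 °C
Reagents that add atoms: (tributylstannyl)methanol, CCCC[Sn](CCCC)(CCCC)CO
Why: Stille coupling of an electron-poor vinyl triflate with the hydroxymethyl stannane under neutral conditions, which spare the silyl ether, the alkyne and the γ-stereocentre.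

Step 13
Reactants: 22 (5R)-5-{4-[(tert-butyldimethylsilyl)oxy]but-2-yn-1-yl}-4-(hydroxymethyl)furan-2(5H)-one
Product: 23 (5R)-5-(4-hydroxybut-2-yn-1-yl)-4-(hydroxymethyl)furan-2(5H)-one
Conditions: HF·pyridine, THF, 0 °C
Reagents that add atoms: none
Why: Fluoride-driven cleavage of the primary silyl ether in a weakly acidic medium, which cannot epimerise the butenolide and frees the propargylic hydroxyl that steers step 14.

Step 14
Reactants: 23 (5R)-5-(4-hydroxybut-2-yn-1-yl)-4-(hydroxymethyl)furan-2(5H)-one
Product: 25 (5R)-5-[(2E)-4-hydroxy-3-iodobut-2-en-1-yl]-4-(hydroxymethyl)furan-2(5H)-one, via vinylstannane 24 (not isolated)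
Conditions: Bu3SnH (slow addition), PdCl2(PPh3)2 (cat.), THF, 0 °C; then I2, 0 °C
Reagents that add atoms: iodine, II
Why: Palladium-catalysed syn hydrostannation should place tin on the alkyne carbon next to the electron-withdrawing CH2OH and hydrogen on the distal carbon, and iododestannylation with retention gives the E-iodide in which CH2OH and the CH2 leading to the butenolide are cis; a minor regioisomer would be removed by chromatography.

Step 15
Reactants: 14 1,3,3-trimethyl-2-[(3E)-3-methylhexa-3,5-dien-1-yl]cyclohex-1-ene; 25 (5R)-5-[(2E)-4-hydroxy-3-iodobut-2-en-1-yl]-4-(hydroxymethyl)furan-2(5H)-one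
Product: 27 (6Z)-neomanoalide, via B-alkyl-9-BBN 26 (not isolated)
Conditions: 14, 9-BBN (1.05 equiv), THF, 0 °C → rt; then 25, PdCl2(dppf) (cat.), AsPh3, aq. K3PO4, DMF, rt
Reagents that add atoms: none
Why: 9-BBN hydroborates only the terminal monosubstituted alkene of the diene (anti-Markovnikov), and the B-alkyl Suzuki–Miyaura coupling transfers the primary alkyl group to the vinyl iodide with retention of geometry, which sets the 6Z alkene; phosphate base at room temperature is chosen to spare the base-sensitive C4–H of the butenolide.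

Compound list
1 | geranyl acetate | CC(C)=CCC/C(C)=C/COC(C)=O | starting material
2 | (2E)-6,7-dibromo-3,7-dimethyloct-2-en-1-yl acetate (racemic) | CC(C)(Br)C(Br)CC/C(C)=C/COC(C)=O | intermediate
3 | (2E)-6-bromo-3,7-dimethylocta-2,6-dien-1-ol | CC(C)=C(Br)CC/C(C)=C/CO | intermediate
4 | methyl 5-oxohexanoate | COC(=O)CCCC(C)=O | starting material
5 | dilithio species of 3 (lithium alkoxide, C6 vinyllithium) | CC(C)=C([Li])CC/C(C)=C/CO[Li] | intermediate
6 | dilithium dialkoxide of methyl (9E)-5,11-dihydroxy-5,9-dimethyl-6-(propan-2-ylidene)undec-9-enoate (racemic) | COC(=O)CCCC(C)(O[Li])C(=C(C)C)CC/C(C)=C/CO[Li] | intermediate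
7 | 6-[(6E)-8-hydroxy-2,6-dimethylocta-2,6-dien-3-yl]-6-methyloxan-2-one (racemic) | CC1(CCCC(=O)O1)C(=C(C)C)CC/C(C)=C/CO | intermediate
8 | bis(trimethylsilyl) derivative of 7: endocyclic silyl ketene acetal and silyl ether (racemic) | CC1(CCC=C(O[Si](C)(C)C)O1)C(=C(C)C)CC/C(C)=C/CO[Si](C)(C)C | intermediate
9 | trimethylsilyl ester, trimethylsilyl ether of 10 (racemic) | CC1=C(CC/C(C)=C/CO[Si](C)(C)C)C(C)(C)C(CC1)C(=O)O[Si](C)(C)C | intermediate
10 | 3-[(3E)-5-hydroxy-3-methylpent-3-en-1-yl]-2,2,4-trimethylcyclohex-3-ene-1-carboxylic acid (racemic) | CC1=C(CC/C(C)=C/CO)C(C)(C)C(CC1)C(=O)O | intermediate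
11 | 2-thioxopyridin-1(2H)-yl ester of 10 (racemic) | CC1=C(CC/C(C)=C/CO)C(C)(C)C(CC1)C(=O)ON1C=CC=CC1=S | intermediate
12 | (2E)-3-methyl-5-(2,6,6-trimethylcyclohex-1-en-1-yl)pent-2-en-1-ol | CC1=C(CC/C(C)=C/CO)C(C)(C)CCC1 | intermediate
13 | (2E)-3-methyl-5-(2,6,6-trimethylcyclohex-1-en-1-yl)pent-2-enal | CC1=C(CC/C(C)=C/C=O)C(C)(C)CCC1 | intermediate
14 | 1,3,3-trimethyl-2-[(3E)-3-methylhexa-3,5-dien-1-yl]cyclohex-1-ene | CC1=C(CC/C(C)=C/C=C)C(C)(C)CCC1 | intermediate
15 | tert-butyldimethyl(prop-2-yn-1-yloxy)silane | C#CCO[Si](C)(C)C(C)(C)C | starting material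
16 | methyl (2R)-oxirane-2-carboxylate | COC(=O)[C@H]1CO1 | starting material
17 | lithium acetylide of 15 | [Li]C#CCO[Si](C)(C)C(C)(C)C | intermediate
18 | methyl (2R)-6-[(tert-butyldimethylsilyl)oxy]-2-hydroxyhex-4-ynoate | COC(=O)[C@H](O)CC#CCO[Si](C)(C)C(C)(C)C | intermediate
19 | methyl (2R)-2-acetoxy-6-[(tert-butyldimethylsilyl)oxy]hex-4-ynoate | COC(=O)[C@H](OC(C)=O)CC#CCO[Si](C)(C)C(C)(C)C | intermediate
20 | (5R)-5-{4-[(tert-butyldimethylsilyl)oxy]but-2-yn-1-yl}-4-hydroxyfuran-2(5H)-one | CC(C)(C)[Si](C)(C)OCC#CC[C@H]1OC(=O)C=C1O | intermediate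
21 | (2R)-2-{4-[(tert-butyldimethylsilyl)oxy]but-2-yn-1-yl}-5-oxo-2,5-dihydrofuran-3-yl trifluoromethanesulfonate | CC(C)(C)[Si](C)(C)OCC#CC[C@H]1OC(=O)C=C1OS(=O)(=O)C(F)(F)F | intermediate
22 | (5R)-5-{4-[(tert-butyldimethylsilyl)oxy]but-2-yn-1-yl}-4-(hydroxymethyl)furan-2(5H)-one | CC(C)(C)[Si](C)(C)OCC#CC[C@H]1OC(=O)C=C1CO | intermediate
23 | (5R)-5-(4-hydroxybut-2-yn-1-yl)-4-(hydroxymethyl)furan-2(5H)-one | OCC#CC[C@H]1OC(=O)C=C1CO | intermediate
24 | (5R)-5-[(2E)-4-hydroxy-3-(tributylstannyl)but-2-en-1-yl]-4-(hydroxymethyl)furan-2(5H)-one | CCCC[Sn](CCCC)(CCCC)/C(CO)=C/C[C@H]1OC(=O)C=C1CO | intermediate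
25 | (5R)-5-[(2E)-4-hydroxy-3-iodobut-2-en-1-yl]-4-(hydroxymethyl)furan-2(5H)-one | I/C(CO)=C/C[C@H]1OC(=O)C=C1CO | intermediate
26 | 9-[(3E)-4-methyl-6-(2,6,6-trimethylcyclohex-1-en-1-yl)hex-3-en-1-yl]-9-borabicyclo[3.3.1]nonane | CC1=C(CC/C(C)=C/CCB2C3CCCC2CCC3)C(C)(C)CCC1 | intermediate
27 | (6Z)-neomanoalide, (4R) | CC1=C(CC/C(C)=C/CC/C(=C/C[C@H]2OC(=O)C=C2CO)CO)C(C)(C)CCC1 | target

Total step count: 15.
Longest linear sequence: 8 steps (steps 1–7 and 15). The branch through steps 8–14 and 15 is equally long.

Steps most likely to fail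

Step 4. Ionisation or elimination at the tertiary allylic C–O bond of the ketene acetal, or C-silylation of the enolate, may outrun the sterically demanding bond formation at the fully substituted alkene terminus. The fallback sets out from 3 and comes back at 12, and it makes the same ring bond by a thermal 6π-electrocyclisation.
- The dilithio species 5, generated from 3 as in step 3, is acylated with N-methoxy-N-methylacetamide to give (6E)-8-hydroxy-6-methyl-3-(propan-2-ylidene)oct-6-en-2-one F1.
- Wittig olefination with allylidenetriphenylphosphorane gives (2E)-3,7-dimethyl-6-(propan-2-ylidene)deca-2,7,9-trien-1-ol F2 as a mixture of 7E and 7Z isomers.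
- Heating in toluene (sealed tube, about 150 °C) with a trace of iodine interconverts the two isomers. The 7Z isomer then closes disrotatorily between C(CH3)2 and the terminal CH2 to give (2E)-3-methyl-5-(2,6,6-trimethylcyclohexa-1,3-dien-1-yl)pent-2-en-1-ol F3.
- Diimide (2-nitrobenzenesulfonylhydrazide, Et3N) saturates only the disubstituted ring alkene and gives 12.

Step 14. Tin and hydrogen may be delivered with poor regiocontrol, because both alkyne carbons carry CH2 groups, and some conjugate reduction of the butenolide may compete. The fallback sets out from 23 and comes back at 25, and it polarises the alkyne with a carbonyl group.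
- MnO2 should oxidise the propargylic alcohol in preference to the electron-poor allylic alcohol on the butenolide, giving 4-[(2R)-3-(hydroxymethyl)-5-oxo-2,5-dihydrofuran-2-yl]but-2-ynal F4.
- Palladium-catalysed hydrostannation of alkynyl carbonyl compounds places tin α to the carbonyl by syn addition. This gives (2E)-4-[(2R)-3-(hydroxymethyl)-5-oxo-2,5-dihydrofuran-2-yl]-2-(tributylstannyl)but-2-enal F5.
- Iodine converts it into (2E)-4-[(2R)-3-(hydroxymethyl)-5-oxo-2,5-dihydrofuran-2-yl]-2-iodobut-2-enal F6.
- Luche reduction (NaBH4, CeCl3, MeOH, −78 °C) of the aldehyde returns 25.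

Step 15. The base needed for boron-to-palladium transfer may erode the configuration at C4 by γ-deprotonation or open the lactone, and site selectivity in the hydroboration may be incomplete. The fallback sets out from 14 and 25 and comes back at 27, using a base-free Negishi coupling.
- The borane 26 from 14 is oxidised (H2O2, NaOH) to (3E)-4-methyl-6-(2,6,6-trimethylcyclohex-1-en-1-yl)hex-3-en-1-ol F7.
- An Appel reaction (I2, PPh3, imidazole) gives 2-[(3E)-6-iodo-3-methylhex-3-en-1-yl]-1,3,3-trimethylcyclohex-1-ene F8.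
- Zinc insertion (Zn, LiCl, THF) gives [(3E)-4-methyl-6-(2,6,6-trimethylcyclohex-1-en-1-yl)hex-3-en-1-yl]zinc iodide F9.
- In parallel, 25 is silylated (Et3SiCl, imidazole) to the bis(triethylsilyl) ether of 25 F10.
- Coupling of the two under PdCl2(dppf) catalysis in THF gives the bis(triethylsilyl) ether of (6Z)-neomanoalide F11, and HF·pyridine releases 27.

Further compounds
F1 | step 4 | (6E)-8-hydroxy-6-methyl-3-(propan-2-ylidene)oct-6-en-2-one | CC(=O)C(=C(C)C)CC/C(C)=C/CO
F2 | step 4 | (2E)-3,7-dimethyl-6-(propan-2-ylidene)deca-2,7,9-trien-1-ol (7E/7Z mixture) | C=CC=C(C)C(=C(C)C)CC/C(C)=C/CO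
F3 | step 4 | (2E)-3-methyl-5-(2,6,6-trimethylcyclohexa-1,3-dien-1-yl)pent-2-en-1-ol | CC1=C(CC/C(C)=C/CO)C(C)(C)CC=C1
F4 | step 14 | 4-[(2R)-3-(hydroxymethyl)-5-oxo-2,5-dihydrofuran-2-yl]but-2-ynal | O=CC#CC[C@H]1OC(=O)C=C1CO
F5 | step 14 | (2E)-4-[(2R)-3-(hydroxymethyl)-5-oxo-2,5-dihydrofuran-2-yl]-2-(tributylstannyl)but-2-enal | CCCC[Sn](CCCC)(CCCC)/C(C=O)=C/C[C@H]1OC(=O)C=C1CO
F6 | step 14 | (2E)-4-[(2R)-3-(hydroxymethyl)-5-oxo-2,5-dihydrofuran-2-yl]-2-iodobut-2-enal | I/C(C=O)=C/C[C@H]1OC(=O)C=C1CO
F7 | step 15 | (3E)-4-methyl-6-(2,6,6-trimethylcyclohex-1-en-1-yl)hex-3-en-1-ol | CC1=C(CC/C(C)=C/CCO)C(C)(C)CCC1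
F8 | step 15 | 2-[(3E)-6-iodo-3-methylhex-3-en-1-yl]-1,3,3-trimethylcyclohex-1-ene | CC1=C(CC/C(C)=C/CCI)C(C)(C)CCC1
F9 | step 15 | [(3E)-4-methyl-6-(2,6,6-trimethylcyclohex-1-en-1-yl)hex-3-en-1-yl]zinc iodide | CC1=C(CC/C(C)=C/CC[Zn]I)C(C)(C)CCC1
F10 | step 15 | bis(triethylsilyl) ether of 25 | CC[Si](CC)(CC)OC/C(I)=C\C[C@H]1OC(=O)C=C1CO[Si](CC)(CC)CC
F11 | step 15 | bis(triethylsilyl) ether of (6Z)-neomanoalide | CC1=C(CC/C(C)=C/CC/C(=C/C[C@H]2OC(=O)C=C2CO[Si](CC)(CC)CC)CO[Si](CC)(CC)CC)C(C)(C)CCC1
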